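**Retrosynthetic overview**
Numbering: C1 lactone C=O, C2 CH2, C3 CH–OO, C4 C(CH3)–O(lactone), C5 CH2, C6 C(CH3)–OO, C7–C18 the chain, phenyl on C18.
Feature: in the 1,2-dioxane ring the carbon path C3–C4–C5–C6 starts and ends at the two peroxide oxygens. Removing O2 and bonding C3 to C6 gives a cyclobutane, namely a 3-alkoxycyclobutanone. This is the (2+2) adduct of a succinate-derived keteniminium ion (C1, C2, C3, C6) and an isopropenyl ether (C5, C4, C4-CH3).
Disconnections, backwards: C8=C9 (diimide, cross-metathesis); lactone O–C1 with equilibration of C3; C6–C7 (allylation of a peroxycarbenium ion); O2 out with C3–C6 restored (aerobic cyclobutanol ring expansion); C6–CH3 (organocerium); C5–C6 and C3–C4 ((2+2)).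
Ring order: cyclobutane (temporary), then 1,2-dioxane, then γ-lactone. Stereochemistry: C4 from the pyrrolidine auxiliary, C6 from C4, C3 from C4.

Key step: step 3

The trans-pyrrolidine is taken as whichever enantiomer induces the (4R) configuration drawn for 8. The sense of induction with an enol ether has to be determined on 8. Both enantiomers of the amine are equally available.

Step 1
Reactants: 1 methyl 4-chloro-4-oxobutanoate; 2 trans-2,5-dimethylpyrrolidine (the enantiomer that gives 8 in step 3)
Product: 3 methyl 4-(trans-2,5-dimethylpyrrolidin-1-yl)-4-oxobutanoate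
Conditions: Et3N, CH2Cl2, 0 °C to rt
Reagents that add atoms: none
Why: N-acylation of a secondary amine by an acid chloride (Schotten–Baumann type) is reliable even for this hindered amine and does not touch the auxiliary centres.

Step 2
Reactants: 4 4-methoxybenzyl acetate
Product: 5 1-methoxy-4-[(prop-1-en-2-yloxy)methyl]benzene
Conditions: Cp2TiMe2 (2 equiv), toluene, 70 °C, dark; filtration through basic alumina
Reagents that add atoms: Cp2TiMe2, C[Ti+2]C.c1cc[cH-]c1.c1cc[cH-]c1
Why: In the Petasis methylenation, thermolysis of Cp2TiMe2 gives Cp2Ti=CH2, which turns the ester C=O into C=CH2 through an oxatitanacyclobutane under non-acidic conditions that the enol ether tolerates; no stereocentre is formed.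

Step 3
Reactants: 3 methyl 4-(trans-2,5-dimethylpyrrolidin-1-yl)-4-oxobutanoate; 5 1-methoxy-4-[(prop-1-en-2-yloxy)methyl]benzene
Product: 8 methyl 2-[(1R,2R)-2-[(4-methoxyphenyl)methoxy]-2-methyl-4-oxocyclobutyl]acetate, via keteniminium triflate 6 (not isolated), via cyclobutaniminium triflate 7 (not isolated)
Conditions: 2,6-di-tert-butylpyridine (1.2 equiv), Tf2O (1.0 equiv), CH2Cl2, −78 to 0 °C; 5 (2 equiv), −78 to −20 °C; aq NaHCO3, rt
Reagents that add atoms: water, O
Why: Proposed new method: Tf2O sulfonylates the amide oxygen of 3 and the hindered pyridine removes a C3 proton to give keteniminium ion 6, the nucleophilic CH2 terminus (C5) of 5 attacks its central carbon (C6), the oxocarbenium ion left at C4 is captured by the enamine carbon C3 to give 7, and water then exchanges the iminium nitrogen for oxygen and releases the auxiliary. The closest known reaction types are the keteniminium–alkene (2+2) cycloaddition, including its auxiliary-controlled form with 2,5-dimethylpyrrolidine amides, and the ketene–enol ether (2+2) route to 3-alkoxycyclobutanones; new is the pairing of a chiral keteniminium salt with a 1,1-disubstituted enol ether. The cyclobutane closes in a stepwise polar manner, formally 4-exo-trig at the C4=O+ acceptor with the C3=C6 enamine bond inside the forming ring, an overlap made possible by the twist about C3–C6 common to ketene-type (2+2) closures. C3 is controlled by the twofold-symmetric pyrrolidine, which allows a single keteniminium geometry and whose methyl group on the C5 side shields one enamine face during closure, and C4 is relayed from C3 because the CH2CO2Me arm should settle trans to the C4 methyl and cis to the slimmer ether oxygen. Regioselectivity is secured by polarity (only the oxygen-bearing C4 can carry the cation), chemoselectivity by forming 6 before 5 is added so that Tf2O never meets the enol ether, and survival of the push–pull ring of 7 by low temperature, a non-nucleophilic counter-ion and prompt buffered hydrolysis. Because C3 is erased later, any (4S) material must be removed here, so the C3/C4 diastereomers of 8 are to be separated before C3 can epimerise and the enantiomeric purity is to be checked at this stage.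

Step 4
Reactants: 8 methyl 2-[(1R,2R)-2-[(4-methoxyphenyl)methoxy]-2-methyl-4-oxocyclobutyl]acetate
Product: 9 methyl 2-[(1S,2R,4S)-4-hydroxy-2-[(4-methoxyphenyl)methoxy]-2,4-dimethylcyclobutyl]acetate
Conditions: MeMgBr, CeCl3 (anhydrous), THF, −78 °C; AcOH/THF quench at −78 °C; crude used directly
Reagents that add atoms: methylmagnesium bromide, C[Mg]Br
Why: In this organocerium (Imamoto) 1,2-addition the weakly basic MeCeCl2 should add to the strained ketone far faster than to the ester, without enolisation or β-elimination of the C4 ether; attack anti to the C3 arm should place the C6 hydroxyl cis to it (a temporary centre erased in step 5), and the cold acidic quench with direct use is meant to forestall lactonisation onto the ester.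

Step 5
Reactants: 9 methyl 2-[(1S,2R,4S)-4-hydroxy-2-[(4-methoxyphenyl)methoxy]-2,4-dimethylcyclobutyl]acetate
Product: 11 methyl 2-[(4R)-6-hydroxy-4-[(4-methoxyphenyl)methoxy]-4,6-dimethyl-1,2-dioxan-3-yl]acetate (C3 epimers; C6 anomers), via hydroperoxy ketone 10 (not isolated)
Conditions: Co(acac)2 (20 mol %), O2 (1 atm), 1,2-dichloroethane, 40 °C
Reagents that add atoms: dioxygen, O=O
Why: In the known cobalt-catalysed aerobic ring expansion of cyclobutanols the cobalt alkoxide gives the C6 alkoxy radical, strain-driven β-scission cuts C3–C6 toward the secondary C3 radical rather than C5–C6 toward a primary one, O2 is captured at C3 and hydroperoxide 10 closes on the new C6 ketone (6-exo-trig hemiperketalisation); C4 is untouched, while C3 forms without control and C6 is anomeric, so both are fixed later (steps 9 and 7).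

Step 6
Reactants: 11 methyl 2-[(4R)-6-hydroxy-4-[(4-methoxyphenyl)methoxy]-4,6-dimethyl-1,2-dioxan-3-yl]acetate
Product: 12 methyl 2-[(4R)-6-acetyloxy-4-[(4-methoxyphenyl)methoxy]-4,6-dimethyl-1,2-dioxan-3-yl]acetate (C3 epimers; C6 anomers)
Conditions: Ac2O, pyridine, DMAP (cat.), CH2Cl2, 0 °C
Reagents that add atoms: acetic anhydride, CC(=O)OC(C)=O
Why: O-acetylation of the hemiperketal hydroxyl, as for lactols, installs a leaving group that a catalytic silyl triflate can ionise at low temperature, which spares the PMB ether; no stereocentre is fixed.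

Step 7
Reactants: 12 methyl 2-[(4R)-6-acetyloxy-4-[(4-methoxyphenyl)methoxy]-4,6-dimethyl-1,2-dioxan-3-yl]acetate
Product: 13 methyl 2-[(4R,6S)-4-[(4-methoxyphenyl)methoxy]-4,6-dimethyl-6-(prop-2-en-1-yl)-1,2-dioxan-3-yl]acetate (C3 epimers)
Conditions: allyltrimethylsilane (3 equiv), TMSOTf (20 mol %), CH2Cl2, −78 °C
Reagents that add atoms: allyltrimethylsilane, C=CC[Si](C)(C)C
Why: In this Hosomi–Sakurai-type allylation of the C6 peroxycarbenium ion, the half-chair with the C4 methyl pseudoequatorial and the C4 ether oxygen pseudoaxial (held over the cation electrostatically) should undergo stereoelectronically preferred axial attack, placing the allyl group cis to the C4 oxygen, i.e. (6S), for either C3 epimer, because the other half-chair would bring the nucleophile in against an axial C4 methyl.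

Step 8
Reactants: 13 methyl 2-[(4R,6S)-4-[(4-methoxyphenyl)methoxy]-4,6-dimethyl-6-(prop-2-en-1-yl)-1,2-dioxan-3-yl]acetate
Product: 14 methyl 2-[(4R,6S)-4-hydroxy-4,6-dimethyl-6-(prop-2-en-1-yl)-1,2-dioxan-3-yl]acetate (C3 epimers)
Conditions: DDQ, CH2Cl2/pH 7 buffer (10:1), 0 °C
Reagents that add atoms: none
Why: In the oxidative PMB cleavage DDQ abstracts hydride from the electron-rich benzylic CH2 and water hydrolyses the resulting cation, while peroxide, terminal alkene and ester are inert and the C4–O bond is not broken, so C4 is retained; partial spontaneous lactonisation of the (3R) epimer would be harmless.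

Step 9
Reactants: 14 methyl 2-[(4R,6S)-4-hydroxy-4,6-dimethyl-6-(prop-2-en-1-yl)-1,2-dioxan-3-yl]acetate
Product: 16 (3S,4aR,7aR)-3,4a-dimethyl-3-(prop-2-en-1-yl)tetrahydro-3H-furo[3,2-c][1,2]dioxin-6(4H)-one, via hydroperoxy enoate 15 (not isolated)
Conditions: NaOMe (0.2 equiv), MeOH, 0 °C to rt; AcOH; then PPTS (cat.), CH2Cl2, rt
Reagents that add atoms: none
Why: Proposed new method: methoxide reversibly removes a C2 proton and expels the C6 peroxide anion from C3 (E1cB, retro-peroxy-Michael) to give open enoate 15, whose 6-exo-trig re-addition returns both C3 epimers, and since only the epimer with the C3 arm cis to the C4 hydroxyl can close a γ-lactone without forcing the C4 and C6 methyl groups into a 1,3-diaxial clash, loss of methanol should drain the equilibrium into cis-fused (3R)-16, so that C3 is set by C4 under thermodynamic control; the protic solvent protonates the β-peroxy enolate before it can collapse to an epoxide; the closest known reaction types are the base-promoted intramolecular conjugate addition of hydroperoxides to enoates and butenolides and the retro-oxa-Michael/oxa-Michael equilibration of tetrahydropyranyl acetates.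

Step 10
Reactants: 17 11-bromoundec-1-ene
Product: 18 11-phenylundec-1-ene
Conditions: PhMgBr, Li2CuCl4 (3 mol %), THF, 0 °C to rt
Reagents that add atoms: phenylmagnesium bromide, Br[Mg]c1ccccc1
Why: Copper-catalysed cross-coupling of a Grignard reagent with a primary alkyl bromide (Kochi coupling) is dependable and leaves the remote terminal alkene as a spectator.

Step 11
Reactants: 16 (3S,4aR,7aR)-3,4a-dimethyl-3-(prop-2-en-1-yl)tetrahydro-3H-furo[3,2-c][1,2]dioxin-6(4H)-one; 18 11-phenylundec-1-ene
Product: 19 (3S,4aR,7aR)-3,4a-dimethyl-3-[(2E)-12-phenyldodec-2-en-1-yl]tetrahydro-3H-furo[3,2-c][1,2]dioxin-6(4H)-one (E expected as major isomer; Z serves equally)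
Conditions: 18 (3 equiv), second-generation Grubbs catalyst (H2IMes)(PCy3)Cl2Ru=CHPh (5 mol %), CH2Cl2, 40 °C
Reagents that add atoms: none
Why: In this olefin cross-metathesis of two terminal alkenes the excess of 18 should favour the cross product, dialkyl peroxides tolerate ruthenium carbenes, and the alkene geometry is irrelevant because the bond is saturated next.

Step 12
Reactants: 19 (3S,4aR,7aR)-3,4a-dimethyl-3-[(2E)-12-phenyldodec-2-en-1-yl]tetrahydro-3H-furo[3,2-c][1,2]dioxin-6(4H)-one
Product: 20 plakortolide K, (3S,4aR,7aR)-3,4a-dimethyl-3-(12-phenyldodecyl)tetrahydro-3H-furo[3,2-c][1,2]dioxin-6(4H)-one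
Conditions: dipotassium azodicarboxylate (excess), AcOH, MeOH/CH2Cl2, 0 °C to rt
Reagents that add atoms: none
Why: Diimide reduction transfers H2 to C8=C9 in a concerted syn manner and leaves the O–O bond, lactone and arene untouched, unlike catalytic hydrogenation, and the mildly acidic medium avoids base-induced opening of the β-peroxy lactone; no stereocentre is touched.

**Compound list**
1 | methyl 4-chloro-4-oxobutanoate | COC(=O)CCC(=O)Cl | starting material
2 | trans-2,5-dimethylpyrrolidine (one enantiomer; its hand not drawn here or in 3, 6 and 7) | CC1CCC(C)N1 | starting material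
3 | methyl 4-(trans-2,5-dimethylpyrrolidin-1-yl)-4-oxobutanoate | COC(=O)CCC(=O)N1C(C)CCC1C | intermediate
4 | 4-methoxybenzyl acetate | CC(=O)OCc1ccc(OC)cc1 | starting material
5 | 1-methoxy-4-[(prop-1-en-2-yloxy)methyl]benzene | C=C(C)OCc1ccc(OC)cc1 | intermediate
6 | 1-(4-methoxy-4-oxobut-1-en-1-ylidene)-trans-2,5-dimethylpyrrolidin-1-ium trifluoromethanesulfonate | COC(=O)CC=C=[N+]1C(C)CCC1C.[O-]S(=O)(=O)C(F)(F)F | intermediate
7 | 1-[(2S,3R)-2-(2-methoxy-2-oxoethyl)-3-[(4-methoxyphenyl)methoxy]-3-methylcyclobutylidene]-trans-2,5-dimethylpyrrolidin-1-ium trifluoromethanesulfonate | COC(=O)C[C@H]1C(=[N+]2C(C)CCC2C)C[C@@]1(C)OCc3ccc(OC)cc3.[O-]S(=O)(=O)C(F)(F)F | intermediate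
8 | methyl 2-[(1R,2R)-2-[(4-methoxyphenyl)methoxy]-2-methyl-4-oxocyclobutyl]acetate | COC(=O)C[C@H]1C(=O)C[C@@]1(C)OCc2ccc(OC)cc2 | intermediate
9 | methyl 2-[(1S,2R,4S)-4-hydroxy-2-[(4-methoxyphenyl)methoxy]-2,4-dimethylcyclobutyl]acetate | COC(=O)C[C@H]1[C@@](C)(O)C[C@@]1(C)OCc2ccc(OC)cc2 | intermediate
10 | methyl (4R)-3-hydroperoxy-4-[(4-methoxyphenyl)methoxy]-4-methyl-6-oxoheptanoate (C3 epimers) | COC(=O)CC(OO)[C@@](C)(CC(C)=O)OCc1ccc(OC)cc1 | intermediate
11 | methyl 2-[(4R)-6-hydroxy-4-[(4-methoxyphenyl)methoxy]-4,6-dimethyl-1,2-dioxan-3-yl]acetate (C3 epimers; C6 anomers) | CC1(O)C[C@@](C)(OCc2ccc(OC)cc2)C(CC(=O)OC)OO1 | intermediate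
12 | methyl 2-[(4R)-6-acetyloxy-4-[(4-methoxyphenyl)methoxy]-4,6-dimethyl-1,2-dioxan-3-yl]acetate (C3 epimers; C6 anomers) | CC(=O)OC1(C)C[C@@](C)(OCc2ccc(OC)cc2)C(CC(=O)OC)OO1 | intermediate
13 | methyl 2-[(4R,6S)-4-[(4-methoxyphenyl)methoxy]-4,6-dimethyl-6-(prop-2-en-1-yl)-1,2-dioxan-3-yl]acetate (C3 epimers) | C[C@]1(CC=C)C[C@@](C)(OCc2ccc(OC)cc2)C(CC(=O)OC)OO1 | intermediate
14 | methyl 2-[(4R,6S)-4-hydroxy-4,6-dimethyl-6-(prop-2-en-1-yl)-1,2-dioxan-3-yl]acetate (C3 epimers) | C[C@]1(CC=C)C[C@@](C)(O)C(CC(=O)OC)OO1 | intermediate
15 | methyl (2E,4R,6S)-6-hydroperoxy-4-hydroxy-4,6-dimethylnona-2,8-dienoate | COC(=O)/C=C/[C@](C)(O)C[C@](C)(CC=C)OO | intermediate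
16 | (3S,4aR,7aR)-3,4a-dimethyl-3-(prop-2-en-1-yl)tetrahydro-3H-furo[3,2-c][1,2]dioxin-6(4H)-one | C[C@]1(CC=C)C[C@@]2(C)OC(=O)C[C@H]2OO1 | intermediate
17 | 11-bromoundec-1-ene | C=CCCCCCCCCCBr | starting material
18 | 11-phenylundec-1-ene | C=CCCCCCCCCCc1ccccc1 | intermediate
19 | (3S,4aR,7aR)-3,4a-dimethyl-3-[(2E)-12-phenyldodec-2-en-1-yl]tetrahydro-3H-furo[3,2-c][1,2]dioxin-6(4H)-one | C[C@]1(C/C=C/CCCCCCCCCc3ccccc3)C[C@@]2(C)OC(=O)C[C@H]2OO1 | intermediate
20 | plakortolide K | C[C@]1(CCCCCCCCCCCCc2ccccc2)C[C@@]2(C)OC(=O)C[C@H]2OO1 | target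

**Step count**
Total steps: 12. Longest linear sequence: 10 (steps 1, 3, 4, 5, 6, 7, 8, 9, 11, 12).

**Steps most likely to fail**

Step 3. Several processes could compete with ring closure:
- The push–pull cyclobutaniminium ring may reopen and leak away, either by loss of the 4-methoxybenzyl cation or by proton loss from the oxocarbenium ion.
- The ester carbonyl may cyclise onto the keteniminium carbon.
- The enol ether may polymerise cationically.
- Facial or C3/C4 selectivity may be weak.

The fallback sets out from 1 and 5 and uses the neutral ketene instead of the cation. Dehydrochlorination of 1 with iPr2NEt in MeCN, in the presence of excess 5, generates the ketene methyl 4-oxobut-3-enoate F1. The established thermal ketene–enol ether (2+2) cycloaddition then gives racemic methyl 2-[2-[(4-methoxyphenyl)methoxy]-2-methyl-4-oxocyclobutyl]acetate F2. Charge annihilation makes this closure irreversible. Preparative chromatography on a chiral stationary phase separates 8 from its enantiomer, methyl 2-[(1S,2S)-2-[(4-methoxyphenyl)methoxy]-2-methyl-4-oxocyclobutyl]acetate F3, which is set aside. The route is rejoined at 8.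

Step 9. Three things could go wrong:
- Enolisation of the methyl ester may be too slow for the (3S) epimer to open.
- The β-peroxy enolate may collapse to an epoxide with O–O cleavage.
- Base may remove the C3 hydrogen and trigger Kornblum–DeLaMare fragmentation.

The fallback sets out from 14 and replaces equilibration by chemical differentiation and separation. With PPTS (cat.) in CH2Cl2 only the (3R) epimer should undergo the ordinary acid-catalysed γ-lactonisation to 16. The unreacted methyl 2-[(3S,4R,6S)-4-hydroxy-4,6-dimethyl-6-(prop-2-en-1-yl)-1,2-dioxan-3-yl]acetate F4, much more polar, is removed by chromatography. The route is rejoined at 16, at the price of the (3S) material.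

Step 7. Four things could go wrong:
- Facial selectivity may be eroded by the developing 1,3-diaxial contact between the incoming allyl group and the C4 benzyloxy group, and may differ between the two C3 epimers.
- The Lewis acid may strip the PMB ether.
- The peroxycarbenium ion may lose a proton.
- The O–O bond may heterolyse.

The fallback sets out from 12 and inverts the order of events, so that the allylation runs on a rigid bicycle. DDQ gives methyl 2-[(4R)-6-acetyloxy-4-hydroxy-4,6-dimethyl-1,2-dioxan-3-yl]acetate F5. PPTS closes only the epimer with the C3 arm cis to the C4 hydroxyl, giving (4aR,7aR)-3,4a-dimethyl-6-oxohexahydrofuro[3,2-c][1,2]dioxin-3-yl acetate F6, which is purified. Allyltrimethylsilane/TMSOTf then acts on a cation whose C4 oxygen is tied back into the lactone as a small axial substituent, with no acid-labile ether present. This should give 16 directly, where the route is rejoined.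

**Further compounds**
F1 | step 3 | methyl 4-oxobut-3-enoate (ketene) | COC(=O)CC=C=O
F2 | step 3 | racemic methyl 2-[2-[(4-methoxyphenyl)methoxy]-2-methyl-4-oxocyclobutyl]acetate | COC(=O)CC1C(=O)CC1(C)OCc1ccc(OC)cc1
F3 | step 3 | methyl 2-[(1S,2S)-2-[(4-methoxyphenyl)methoxy]-2-methyl-4-oxocyclobutyl]acetate | COC(=O)C[C@@H]1C(=O)C[C@]1(C)OCc2ccc(OC)cc2
F4 | step 9 | methyl 2-[(3S,4R,6S)-4-hydroxy-4,6-dimethyl-6-(prop-2-en-1-yl)-1,2-dioxan-3-yl]acetate | C[C@]1(CC=C)C[C@@](C)(O)[C@H](CC(=O)OC)OO1
F5 | step 7 | methyl 2-[(4R)-6-acetyloxy-4-hydroxy-4,6-dimethyl-1,2-dioxan-3-yl]acetate | CC(=O)OC1(C)C[C@@](C)(O)C(CC(=O)OC)OO1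
F6 | step 7 | (4aR,7aR)-3,4a-dimethyl-6-oxohexahydrofuro[3,2-c][1,2]dioxin-3-yl acetate | CC(=O)OC1(C)C[C@@]2(C)OC(=O)C[C@H]2OO1
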